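**Strategy.** The route rests on closing the cyclohexane at the C-1–C-6 bond, at the ring end of the tetrasubstituted exocyclic C-1=C(CH3)CHO alkene. Its two ring neighbours (C-2H bearing the hydroxypropyl arm and C-6H2) are too alike for a late carbonyl olefination to distinguish. A 9-BBN hydroboration followed by palladium-catalysed B-alkyl Suzuki–Miyaura coupling converts an acyclic, geometrically defined (E)-enol triflate into the ring in one operation and carries its geometry over unchanged. The precursor is an acyclic vinyl carbinol (C-4, silyl-capped) that carries the C-2/C-3 stereodiad from an enantioselective Ireland–Claisen rearrangement and, at C-1, the enol triflate of an α-methyl β-keto ester.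

Key step: step 13

Assumption: the (4S,5S)-enantiomer of the diazaborolidinyl bromide in step 3 is taken to deliver the (2S,3R)-acid 8; should the sense of induction be opposite, its (4R,5R)-enantiomer is used and nothing else changes.

Numbering: ring C-1 is the alkylidene carbon, C-2 the CH bearing the three-carbon arm, C-3 the quaternary carbon, C-4 the carbinol carbon, C-5 and C-6 the methylenes. Acyclic intermediates use the same numbers for the same atoms.

Precursor design: the C-4 oxygen is carried as a triethylsilyl ether from 15 to 34. Left free, it sits 1,4 to C-1; it would close a five-membered hemiketal at the β-keto ester stage and would displace the sulfonate from the enol triflate by addition–elimination under the basic coupling conditions. The carbon skeletons of precursor 21 and product 23 are otherwise as required.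

Step 1
Reactants: 1 δ-valerolactone (oxan-2-one)
Product: 4 5-(tert-butyldimethylsilyloxy)pentanoic acid, via sodium 5-hydroxypentanoate 2 (not isolated), via tert-butyldimethylsilyl 5-(tert-butyldimethylsilyloxy)pentanoate 3 (not isolated)
Conditions: NaOH, MeOH/H2O, 60 °C, then evaporation; t-BuMe2SiCl, imidazole, DMF, rt; K2CO3, MeOH/THF/H2O, rt; pH 4–5
Reagents that add atoms: sodium hydroxide, [Na+].[OH-]; tert-butyldimethylsilyl chloride, CC(C)(C)[Si](C)(C)Cl
Why: Saponification opens the lactone, silylation caps both oxygens, and carbonate cleaves only the labile silyl ester, a standard protection sequence for hydroxy acids.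

Step 2
Reactants: 4 5-(tert-butyldimethylsilyloxy)pentanoic acid; 5 (2E,6E)-farnesol
Product: 6 (2E,6E)-farnesyl 5-(tert-butyldimethylsilyloxy)pentanoate
Conditions: DCC, 4-(dimethylamino)pyridine (cat.), CH2Cl2, 0 °C → rt
Reagents that add atoms: none
Why: Steglich esterification acylates the primary allylic alcohol under neutral conditions, so neither allylic transposition nor desilylation is expected.

Step 3
Reactants: 6 (2E,6E)-farnesyl 5-(tert-butyldimethylsilyloxy)pentanoate
Product: 8 (2S,3R,6E)-2-[3-(tert-butyldimethylsilyloxy)propyl]-3-ethenyl-3,7,11-trimethyldodeca-6,10-dienoic acid, via boron ketene acetal 7 (not isolated)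
Conditions: (4S,5S)-2-bromo-1,3-bis{[3,5-bis(trifluoromethyl)phenyl]sulfonyl}-4,5-diphenyl-1,3,2-diazaborolidine (1.2 equiv), i-Pr2NEt, CH2Cl2, −78 °C; then −20 → 4 °C, several days; aqueous work-up
Reagents that add atoms: none
Why: Enantioselective Ireland–Claisen rearrangement, in which the amine/bromoborane pair in dichloromethane should form the Z(O) boron ketene acetal, a chair transition state with the E-trisubstituted allyl unit places the arm on C-2 and the homogeranyl chain on C-3 syn along the C-1–C-2–C-3–vinyl backbone, and the C2-symmetric controller selects the enolate face and so the absolute configuration of the tertiary C-2 and quaternary C-3 centres.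

Step 4
Reactants: 8 (2S,3R,6E)-2-[3-(tert-butyldimethylsilyloxy)propyl]-3-ethenyl-3,7,11-trimethyldodeca-6,10-dienoic acid
Product: 9 methyl (2S,3R,6E)-2-[3-(tert-butyldimethylsilyloxy)propyl]-3-ethenyl-3,7,11-trimethyldodeca-6,10-dienoate
Conditions: Me3SiCHN2, MeOH/PhMe, 0 °C → rt
Reagents that add atoms: (trimethylsilyl)diazomethane, C[Si](C)(C)C=[N+]=[N-]
Why: O-Methylation of the carboxylic acid by the diazoalkane esterifies the hindered acid without touching alkenes or the silyl ether, and removes the free carboxyl group that would undergo oxypalladation in the next step.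

Step 5
Reactants: 9 methyl (2S,3R,6E)-2-[3-(tert-butyldimethylsilyloxy)propyl]-3-ethenyl-3,7,11-trimethyldodeca-6,10-dienoate
Product: 10 methyl (2S,3S,6E)-3-acetyl-2-[3-(tert-butyldimethylsilyloxy)propyl]-3,7,11-trimethyldodeca-6,10-dienoate
Conditions: PdCl2 (10 mol %), CuCl, O2 (1 atm), DMF/H2O, rt
Reagents that add atoms: water, O
Why: Wacker–Tsuji oxidation converts the only monosubstituted alkene into the methyl ketone by Markovnikov hydroxypalladation and β-hydride elimination, the trisubstituted chain alkenes being too hindered to compete for divalent palladium.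

Step 6
Reactants: 10 methyl (2S,3S,6E)-3-acetyl-2-[3-(tert-butyldimethylsilyloxy)propyl]-3,7,11-trimethyldodeca-6,10-dienoate; 11 vinylmagnesium bromide
Product: 13 (3S,4S,5S)-3-[3-(tert-butyldimethylsilyloxy)propyl]-4-[(3E)-4,8-dimethylnona-3,7-dien-1-yl]-5-ethenyl-4,5-dimethyloxolan-2-one, via bromomagnesium alkoxide 12 (not isolated)
Conditions: THF, −78 → 0 °C; then rt
Reagents that add atoms: none
Why: Grignard 1,2-addition under Felkin–Anh control (the branched C-2 substituent of quaternary C-3 anti to the incoming vinyl group, which passes the C-3 methyl and not the homogeranyl chain) should set C-4 as in the target, and the alkoxide then acylates itself on the neighbouring methyl ester to give a γ-lactone from which any C-4 epimer can be removed by chromatography.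

Step 7
Reactants: 13 (3S,4S,5S)-3-[3-(tert-butyldimethylsilyloxy)propyl]-4-[(3E)-4,8-dimethylnona-3,7-dien-1-yl]-5-ethenyl-4,5-dimethyloxolan-2-one
Product: 14 (2S,3S,6E)-2-[3-(tert-butyldimethylsilyloxy)propyl]-3-[(2S)-2-hydroxybut-3-en-2-yl]-3,7,11-trimethyldodeca-6,10-dien-1-ol
Conditions: LiAlH4, THF, 0 °C → rt
Reagents that add atoms: none
Why: Hydride reduction opens the lactone to the 1,4-diol without affecting alkenes, the silyl ether or any stereocentre.

Step 8
Reactants: 14 (2S,3S,6E)-2-[3-(tert-butyldimethylsilyloxy)propyl]-3-[(2S)-2-hydroxybut-3-en-2-yl]-3,7,11-trimethyldodeca-6,10-dien-1-ol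
Product: 15 bis(triethylsilyl) ether of 14 (primary C-1 and tertiary C-4 oxygens silylated)
Conditions: Et3SiOTf, 2,6-lutidine, CH2Cl2, −78 → 0 °C
Reagents that add atoms: triethylsilyl trifluoromethanesulfonate, CC[Si](CC)(CC)OS(=O)(=O)C(F)(F)F
Why: The silyl triflate with a hindered pyridine base silylates even the congested tertiary hydroxyl, which must be masked before C-1 becomes a ketone.

Step 9
Reactants: 15 bis(triethylsilyl) ether of 14
Product: 16 (2S,3S,6E)-2-[3-(tert-butyldimethylsilyloxy)propyl]-3,7,11-trimethyl-3-[(2S)-2-(triethylsilyloxy)but-3-en-2-yl]dodeca-6,10-dienal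
Conditions: (COCl)2, DMSO, CH2Cl2, −78 → −35 °C; Et3N, −78 °C → rt
Reagents that add atoms: none
Why: Under Swern conditions a primary triethylsilyl ether is cleaved and oxidised directly to the aldehyde by the activated sulfoxide, while the tertiary triethylsilyl ether and the primary tert-butyldimethylsilyl ether are too hindered or too robust to react.

Step 10
Reactants: 16 (2S,3S,6E)-2-[3-(tert-butyldimethylsilyloxy)propyl]-3,7,11-trimethyl-3-[(2S)-2-(triethylsilyloxy)but-3-en-2-yl]dodeca-6,10-dienal; 17 ethyl propionate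
Product: 19 ethyl (4S,5S,8E)-4-[3-(tert-butyldimethylsilyloxy)propyl]-3-hydroxy-2,5,9,13-tetramethyl-5-[(2S)-2-(triethylsilyloxy)but-3-en-2-yl]tetradeca-8,12-dienoate (mixture at C-2 and C-3 of the ester chain), via lithium enolate of ethyl propionate 18 (not isolated)
Conditions: LiN(i-Pr)2, THF, −78 °C (17 → 18); then 16, −78 °C
Reagents that add atoms: none
Why: Aldol addition of the lithium ester enolate to the hindered aldehyde is fast at low temperature, and the two new centres need no control because both are erased in steps 11 and 12.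

Step 11
Reactants: 19 ethyl (4S,5S,8E)-4-[3-(tert-butyldimethylsilyloxy)propyl]-3-hydroxy-2,5,9,13-tetramethyl-5-[(2S)-2-(triethylsilyloxy)but-3-en-2-yl]tetradeca-8,12-dienoate
Product: 20 ethyl (4S,5S,8E)-4-[3-(tert-butyldimethylsilyloxy)propyl]-2,5,9,13-tetramethyl-3-oxo-5-[(2S)-2-(triethylsilyloxy)but-3-en-2-yl]tetradeca-8,12-dienoate (mixture at the α-methyl carbon)
Conditions: Dess–Martin periodinane, NaHCO3, CH2Cl2, rt
Reagents that add atoms: none
Why: Dess–Martin oxidation gives the α-methyl β-keto ester under buffered, non-epimerising conditions, enolisation being confined to the doubly activated carbon and not to C-2.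

Step 12
Reactants: 20 ethyl (4S,5S,8E)-4-[3-(tert-butyldimethylsilyloxy)propyl]-2,5,9,13-tetramethyl-3-oxo-5-[(2S)-2-(triethylsilyloxy)but-3-en-2-yl]tetradeca-8,12-dienoate
Product: 21 ethyl (2E,4S,5S,8E)-4-[3-(tert-butyldimethylsilyloxy)propyl]-2,5,9,13-tetramethyl-5-[(2S)-2-(triethylsilyloxy)but-3-en-2-yl]-3-(trifluoromethylsulfonyloxy)tetradeca-2,8,12-trienoate
Conditions: Tf2O, aq. Me4NOH, PhMe, 0 °C
Reagents that add atoms: trifluoromethanesulfonic anhydride, O=S(=O)(OS(=O)(=O)C(F)(F)F)C(F)(F)F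
Why: O-Sulfonylation of a non-chelated tetraalkylammonium enolate, in which the enolate oxygen should lie anti to the ester carbonyl (dipole minimisation, with the bulky C-2 branch next to the twistable ester and not the methyl group), so the triflate is placed trans to the ester and cis to the methyl group (E), whereas lithium or sodium enolates would chelate and give the other isomer.

Step 13
Reactants: 21 ethyl (2E,4S,5S,8E)-4-[3-(tert-butyldimethylsilyloxy)propyl]-2,5,9,13-tetramethyl-5-[(2S)-2-(triethylsilyloxy)but-3-en-2-yl]-3-(trifluoromethylsulfonyloxy)tetradeca-2,8,12-trienoate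
Product: 23 ethyl (2Z)-2-[(2R,3S,4S)-2-[3-(tert-butyldimethylsilyloxy)propyl]-3-[(3E)-4,8-dimethylnona-3,7-dien-1-yl]-3,4-dimethyl-4-(triethylsilyloxy)cyclohexylidene]propanoate, via B-alkyl-9-borabicyclo[3.3.1]nonane 22 (not isolated)
Conditions: 9-BBN (dimer), THF, 0 °C → rt; then PdCl2(dppf) (dppf = 1,1′-bis(diphenylphosphino)ferrocene, 10 mol %), AsPh3, Cs2CO3, DMF/THF/H2O, 50 °C, high dilution
Reagents that add atoms: none
Why: 9-Borabicyclo[3.3.1]nonane places boron on the terminal carbon (C-6) of the only monosubstituted alkene, the trisubstituted chain alkenes and the electron-poor tetrasubstituted enoate being too hindered to compete, and gives primary alkylborane 22. Zerovalent palladium then inserts into the alkenyl C–O bond of the triflate, the base-activated borane hands its primary alkyl group to divalent palladium, and reductive elimination from the seven-membered palladacycle forms the C-1–C-6 σ-bond; the closest known reaction type is the intramolecular B-alkyl Suzuki–Miyaura coupling of alkenyl triflates and halides to exocyclic alkenes. The six-membered ring closes by sp3–sp2 coupling at the carbon that carried the sulfonate, which ends up as C-1, so the alkene lies outside the new ring (exo mode). No stereocentre is formed, and C-2, C-3 and C-4 take no part in bond making. The selectivity needed is transfer of alkene geometry, secured because oxidative addition and reductive elimination at an alkenyl carbon both go with retention, so the E-triflate (sulfonate cis to methyl) should give only the Z-alkylidene ester with the ester cis to C-2. Ring closure must also outrun intermolecular coupling and attack of oxygen nucleophiles on the β-sulfonyloxy enoate, which high dilution and the silyl cap on the C-4 oxygen are meant to secure.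

Step 14
Reactants: 23 ethyl (2Z)-2-[(2R,3S,4S)-2-[3-(tert-butyldimethylsilyloxy)propyl]-3-[(3E)-4,8-dimethylnona-3,7-dien-1-yl]-3,4-dimethyl-4-(triethylsilyloxy)cyclohexylidene]propanoate
Product: 24 ethyl (2Z)-2-[(2R,3S,4S)-2-[3-(tert-butyldimethylsilyloxy)propyl]-3-[(3E,7E)-9-hydroxy-4,8-dimethylnona-3,7-dien-1-yl]-3,4-dimethyl-4-(triethylsilyloxy)cyclohexylidene]propanoate
Conditions: SeO2 (cat.), t-BuOOH, salicylic acid (cat.), CH2Cl2, rt
Reagents that add atoms: selenium dioxide (catalytic oxygen carrier), O=[Se]=O; tert-butyl hydroperoxide, CC(C)(C)OO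
Why: Selenium dioxide allylic oxidation (ene reaction, then [2,3]-sigmatropic shift) attacks the most electron-rich, terminal trisubstituted alkene at its E-methyl group, while the internal chain alkene reacts more slowly and the enoate is deactivated.

Step 15
Reactants: 24 ethyl (2Z)-2-[(2R,3S,4S)-2-[3-(tert-butyldimethylsilyloxy)propyl]-3-[(3E,7E)-9-hydroxy-4,8-dimethylnona-3,7-dien-1-yl]-3,4-dimethyl-4-(triethylsilyloxy)cyclohexylidene]propanoate
Product: 25 ethyl (2Z)-2-[(2R,3S,4S)-3-[(3E,7E)-9-bromo-4,8-dimethylnona-3,7-dien-1-yl]-2-[3-(tert-butyldimethylsilyloxy)propyl]-3,4-dimethyl-4-(triethylsilyloxy)cyclohexylidene]propanoate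
Conditions: CBr4, PPh3, CH2Cl2, −20 → 0 °C
Reagents that add atoms: carbon tetrabromide, BrC(Br)(Br)Br
Why: Appel bromination converts the primary allylic alcohol into the bromide by direct displacement at the primary carbon, under neutral conditions that leave the silyl ethers and alkene geometry intact.

Step 16
Reactants: 26 3-methylbut-2-enal; 27 propane-1,3-dithiol
Product: 28 2-(2-methylprop-1-en-1-yl)-1,3-dithiane
Conditions: BF3·OEt2 (cat.), CH2Cl2, −20 → 0 °C
Reagents that add atoms: none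
Why: Lewis-acid thioacetalisation gives the dithiane at the carbonyl carbon, conjugate thiol addition being disfavoured at the fully substituted β-carbon.

Step 17
Reactants: 28 2-(2-methylprop-1-en-1-yl)-1,3-dithiane; 25 ethyl (2Z)-2-[(2R,3S,4S)-3-[(3E,7E)-9-bromo-4,8-dimethylnona-3,7-dien-1-yl]-2-[3-(tert-butyldimethylsilyloxy)propyl]-3,4-dimethyl-4-(triethylsilyloxy)cyclohexylidene]propanoate
Product: 30 ethyl (2Z)-2-[(2R,3S,4S)-2-[3-(tert-butyldimethylsilyloxy)propyl]-3-[(3E,7E)-4,8-dimethyl-9-[2-(2-methylprop-1-en-1-yl)-1,3-dithian-2-yl]nona-3,7-dien-1-yl]-3,4-dimethyl-4-(triethylsilyloxy)cyclohexylidene]propanoate, via 2-lithio-1,3-dithiane 29 (not isolated)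
Conditions: n-BuLi, THF, −78 → −30 °C (28 → 29); then 25, −78 °C
Reagents that add atoms: none
Why: Corey–Seebach alkylation, in which the sulfur-stabilised allyl anion reacts with the primary allylic bromide at the dithiane carbon (its other terminus is fully substituted) much faster than it can attack the hindered tetrasubstituted enoate.

Step 18
Reactants: 30 ethyl (2Z)-2-[(2R,3S,4S)-2-[3-(tert-butyldimethylsilyloxy)propyl]-3-[(3E,7E)-4,8-dimethyl-9-[2-(2-methylprop-1-en-1-yl)-1,3-dithian-2-yl]nona-3,7-dien-1-yl]-3,4-dimethyl-4-(triethylsilyloxy)cyclohexylidene]propanoate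
Product: 31 ethyl (2Z)-2-[(2R,3S,4S)-2-[3-(tert-butyldimethylsilyloxy)propyl]-3,4-dimethyl-4-(triethylsilyloxy)-3-[(3E,7E)-4,8,12-trimethyl-10-oxotrideca-3,7,11-trien-1-yl]cyclohexylidene]propanoate
Conditions: MeI, CaCO3, MeCN/H2O, 40 °C
Reagents that add atoms: water, O
Why: S-Methylation makes the sulfur atoms leaving groups and water takes their place, an alkylative dithiane hydrolysis that is inert toward alkenes, esters and silyl ethers and is run at neutral pH so that the skipped enone does not move into conjugation.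

Step 19
Reactants: 31 ethyl (2Z)-2-[(2R,3S,4S)-2-[3-(tert-butyldimethylsilyloxy)propyl]-3,4-dimethyl-4-(triethylsilyloxy)-3-[(3E,7E)-4,8,12-trimethyl-10-oxotrideca-3,7,11-trien-1-yl]cyclohexylidene]propanoate
Product: 32 ethyl (2Z)-2-[(2R,3S,4S)-2-[3-(tert-butyldimethylsilyloxy)propyl]-3-[(3E,7E,10S)-10-hydroxy-4,8,12-trimethyltrideca-3,7,11-trien-1-yl]-3,4-dimethyl-4-(triethylsilyloxy)cyclohexylidene]propanoate
Conditions: (R)-1-methyl-3,3-diphenyltetrahydro-1H,3H-pyrrolo[1,2-c][1,3,2]oxazaborole (20 mol %), catecholborane, PhMe, −78 °C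
Reagents that add atoms: none
Why: Corey–Bakshi–Shibata reduction, in which the alkenyl group of the enone acts as the large substituent and the R-configured catalyst should deliver hydride to give the (S)-allylic alcohol, catecholborane at low temperature sparing the ester and the alkenes.

Step 20
Reactants: 32 ethyl (2Z)-2-[(2R,3S,4S)-2-[3-(tert-butyldimethylsilyloxy)propyl]-3-[(3E,7E,10S)-10-hydroxy-4,8,12-trimethyltrideca-3,7,11-trien-1-yl]-3,4-dimethyl-4-(triethylsilyloxy)cyclohexylidene]propanoate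
Product: 33 (2Z)-2-[(2R,3S,4S)-2-[3-(tert-butyldimethylsilyloxy)propyl]-3-[(3E,7E,10S)-10-hydroxy-4,8,12-trimethyltrideca-3,7,11-trien-1-yl]-3,4-dimethyl-4-(triethylsilyloxy)cyclohexylidene]propan-1-ol
Conditions: i-Bu2AlH, CH2Cl2, −78 °C; aq. potassium sodium tartrate
Reagents that add atoms: none
Why: Aluminium hydride 1,2-reduction of the α,β-unsaturated ester gives the primary allylic alcohol without conjugate reduction or change of alkene geometry.

Step 21
Reactants: 33 (2Z)-2-[(2R,3S,4S)-2-[3-(tert-butyldimethylsilyloxy)propyl]-3-[(3E,7E,10S)-10-hydroxy-4,8,12-trimethyltrideca-3,7,11-trien-1-yl]-3,4-dimethyl-4-(triethylsilyloxy)cyclohexylidene]propan-1-ol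
Product: 34 (2Z)-2-[(2R,3S,4S)-2-[3-(tert-butyldimethylsilyloxy)propyl]-3-[(3E,7E,10S)-10-hydroxy-4,8,12-trimethyltrideca-3,7,11-trien-1-yl]-3,4-dimethyl-4-(triethylsilyloxy)cyclohexylidene]propanal
Conditions: 2,2,6,6-tetramethylpiperidin-1-oxyl (cat.), PhI(OAc)2, CH2Cl2, rt
Reagents that add atoms: none
Why: Oxoammonium-mediated oxidation is strongly selective for primary over secondary alcohols, so the ring-side primary allylic alcohol should give the enal while the secondary allylic alcohol of the side chain survives, the arm oxygen still being silylated.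

Step 22
Reactants: 34 (2Z)-2-[(2R,3S,4S)-2-[3-(tert-butyldimethylsilyloxy)propyl]-3-[(3E,7E,10S)-10-hydroxy-4,8,12-trimethyltrideca-3,7,11-trien-1-yl]-3,4-dimethyl-4-(triethylsilyloxy)cyclohexylidene]propanal
Product: 35 (2Z)-2-[(2R,3S,4S)-4-hydroxy-3-[(3E,7E,10S)-10-hydroxy-4,8,12-trimethyltrideca-3,7,11-trien-1-yl]-2-(3-hydroxypropyl)-3,4-dimethylcyclohexylidene]propanal
Conditions: Bu4NF, AcOH, THF, rt
Reagents that add atoms: none
Why: Acetic acid-buffered fluoride removes both silyl groups at near-neutral pH, which avoids base-induced dienolate formation from the enal (loss of alkene geometry) and acid-induced ionisation of the allylic alcohol.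

Step 23
Reactants: 35 (2Z)-2-[(2R,3S,4S)-4-hydroxy-3-[(3E,7E,10S)-10-hydroxy-4,8,12-trimethyltrideca-3,7,11-trien-1-yl]-2-(3-hydroxypropyl)-3,4-dimethylcyclohexylidene]propanal
Product: 36 (2Z)-2-[(2R,3S,4S)-3-[(3E,7E,10S)-10-[(2R)-3,3-dimethyloxiran-2-yl]-10-hydroxy-4,8-dimethyldeca-3,7-dien-1-yl]-4-hydroxy-2-(3-hydroxypropyl)-3,4-dimethylcyclohexylidene]propanal (CNP0161066.1)
Conditions: VO(acac)2 (cat.), t-BuOOH, CH2Cl2, 0 °C
Reagents that add atoms: tert-butyl hydroperoxide, CC(C)(C)OO
Why: Hydroxyl-directed epoxidation touches only the alkene of the allylic alcohol (the other alkenes lack a nearby directing hydroxyl or are electron-poor), and 1,3-allylic strain from the cis-methyl group fixes the carbinol hydrogen in the alkene plane so that oxygen is delivered from the hydroxyl face to give the threo epoxy alcohol, i.e. the (R)-epoxide carbon next to the (S)-carbinol.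

**Compound list**

1 | δ-valerolactone (oxan-2-one) | O=C1CCCCO1 | starting material
2 | sodium 5-hydroxypentanoate | [Na+].[O-]C(=O)CCCCO | intermediate
3 | tert-butyldimethylsilyl 5-(tert-butyldimethylsilyloxy)pentanoate | CC(C)(C)[Si](C)(C)OCCCCC(=O)O[Si](C)(C)C(C)(C)C | intermediate
4 | 5-(tert-butyldimethylsilyloxy)pentanoic acid | OC(=O)CCCCO[Si](C)(C)C(C)(C)C | intermediate
5 | (2E,6E)-farnesol | CC(C)=CCC/C(C)=C/CC/C(C)=C/CO | starting material
6 | (2E,6E)-farnesyl 5-(tert-butyldimethylsilyloxy)pentanoate | CC(C)=CCC/C(C)=C/CC/C(C)=C/COC(=O)CCCCO[Si](C)(C)C(C)(C)C | intermediate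
7 | Z(O) boron ketene acetal of 6 bearing the (4S,5S)-diazaborolidinyl group on oxygen | CC(C)=CCC/C(C)=C/CC/C(C)=C/CO/C(OB1N(S(=O)(=O)c2cc(cc(c2)C(F)(F)F)C(F)(F)F)[C@@H](c2ccccc2)[C@H](c2ccccc2)N1S(=O)(=O)c1cc(cc(c1)C(F)(F)F)C(F)(F)F)=C/CCCO[Si](C)(C)C(C)(C)C | intermediate
8 | (2S,3R,6E)-2-[3-(tert-butyldimethylsilyloxy)propyl]-3-ethenyl-3,7,11-trimethyldodeca-6,10-dienoic acid | OC(=O)[C@@H](CCCO[Si](C)(C)C(C)(C)C)[C@](C)(CC/C=C(\C)CCC=C(C)C)C=C | intermediate
9 | methyl (2S,3R,6E)-2-[3-(tert-butyldimethylsilyloxy)propyl]-3-ethenyl-3,7,11-trimethyldodeca-6,10-dienoate | COC(=O)[C@@H](CCCO[Si](C)(C)C(C)(C)C)[C@](C)(CC/C=C(\C)CCC=C(C)C)C=C | intermediate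
10 | methyl (2S,3S,6E)-3-acetyl-2-[3-(tert-butyldimethylsilyloxy)propyl]-3,7,11-trimethyldodeca-6,10-dienoate | COC(=O)[C@@H](CCCO[Si](C)(C)C(C)(C)C)[C@](C)(CC/C=C(\C)CCC=C(C)C)C(C)=O | intermediate
11 | vinylmagnesium bromide | C=C[Mg]Br | starting material
12 | bromomagnesium alkoxide of the (S)-vinyl carbinol formed from 10 | COC(=O)[C@@H](CCCO[Si](C)(C)C(C)(C)C)[C@](C)(CC/C=C(\C)CCC=C(C)C)[C@@](C)(O[Mg]Br)C=C | intermediate
13 | (3S,4S,5S)-3-[3-(tert-butyldimethylsilyloxy)propyl]-4-[(3E)-4,8-dimethylnona-3,7-dien-1-yl]-5-ethenyl-4,5-dimethyloxolan-2-one | O=C1[C@@H](CCCO[Si](C)(C)C(C)(C)C)[C@](C)(CC/C=C(\C)CCC=C(C)C)[C@](C)(C=C)O1 | intermediate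
14 | (2S,3S,6E)-2-[3-(tert-butyldimethylsilyloxy)propyl]-3-[(2S)-2-hydroxybut-3-en-2-yl]-3,7,11-trimethyldodeca-6,10-dien-1-ol | OC[C@@H](CCCO[Si](C)(C)C(C)(C)C)[C@](C)(CC/C=C(\C)CCC=C(C)C)[C@@](C)(O)C=C | intermediate
15 | bis(triethylsilyl) ether of 14 | CC[Si](CC)(CC)OC[C@@H](CCCO[Si](C)(C)C(C)(C)C)[C@](C)(CC/C=C(\C)CCC=C(C)C)[C@@](C)(O[Si](CC)(CC)CC)C=C | intermediate
16 | (2S,3S,6E)-2-[3-(tert-butyldimethylsilyloxy)propyl]-3,7,11-trimethyl-3-[(2S)-2-(triethylsilyloxy)but-3-en-2-yl]dodeca-6,10-dienal | O=C[C@@H](CCCO[Si](C)(C)C(C)(C)C)[C@](C)(CC/C=C(\C)CCC=C(C)C)[C@@](C)(O[Si](CC)(CC)CC)C=C | intermediate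
17 | ethyl propionate | CCC(=O)OCC | starting material
18 | lithium E(O)-enolate of ethyl propionate | CCO/C(O[Li])=C\C | intermediate
19 | ethyl (4S,5S,8E)-4-[3-(tert-butyldimethylsilyloxy)propyl]-3-hydroxy-2,5,9,13-tetramethyl-5-[(2S)-2-(triethylsilyloxy)but-3-en-2-yl]tetradeca-8,12-dienoate (mixture at C-2 and C-3 of the ester chain) | CCOC(=O)C(C)C(O)[C@@H](CCCO[Si](C)(C)C(C)(C)C)[C@](C)(CC/C=C(\C)CCC=C(C)C)[C@@](C)(O[Si](CC)(CC)CC)C=C | intermediate
20 | ethyl (4S,5S,8E)-4-[3-(tert-butyldimethylsilyloxy)propyl]-2,5,9,13-tetramethyl-3-oxo-5-[(2S)-2-(triethylsilyloxy)but-3-en-2-yl]tetradeca-8,12-dienoate (mixture at the α-methyl carbon) | CCOC(=O)C(C)C(=O)[C@@H](CCCO[Si](C)(C)C(C)(C)C)[C@](C)(CC/C=C(\C)CCC=C(C)C)[C@@](C)(O[Si](CC)(CC)CC)C=C | intermediate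
21 | ethyl (2E,4S,5S,8E)-4-[3-(tert-butyldimethylsilyloxy)propyl]-2,5,9,13-tetramethyl-5-[(2S)-2-(triethylsilyloxy)but-3-en-2-yl]-3-(trifluoromethylsulfonyloxy)tetradeca-2,8,12-trienoate (ring-closure precursor) | C/C(C(=O)OCC)=C(\OS(=O)(=O)C(F)(F)F)[C@@H](CCCO[Si](C)(C)C(C)(C)C)[C@](C)(CC/C=C(\C)CCC=C(C)C)[C@@](C)(O[Si](CC)(CC)CC)C=C | intermediate
22 | B-alkyl-9-borabicyclo[3.3.1]nonane from hydroboration of the vinyl group of 21 | C/C(C(=O)OCC)=C(\OS(=O)(=O)C(F)(F)F)[C@@H](CCCO[Si](C)(C)C(C)(C)C)[C@](C)(CC/C=C(\C)CCC=C(C)C)[C@@](C)(O[Si](CC)(CC)CC)CCB1C2CCCC1CCC2 | intermediate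
23 | ethyl (2Z)-2-[(2R,3S,4S)-2-[3-(tert-butyldimethylsilyloxy)propyl]-3-[(3E)-4,8-dimethylnona-3,7-dien-1-yl]-3,4-dimethyl-4-(triethylsilyloxy)cyclohexylidene]propanoate (ring-closure product) | C/C(C(=O)OCC)=C1\CC[C@](C)(O[Si](CC)(CC)CC)[C@@](C)(CC/C=C(\C)CCC=C(C)C)[C@@H]1CCCO[Si](C)(C)C(C)(C)C | intermediate
24 | ethyl (2Z)-2-[(2R,3S,4S)-2-[3-(tert-butyldimethylsilyloxy)propyl]-3-[(3E,7E)-9-hydroxy-4,8-dimethylnona-3,7-dien-1-yl]-3,4-dimethyl-4-(triethylsilyloxy)cyclohexylidene]propanoate | C/C(C(=O)OCC)=C1\CC[C@](C)(O[Si](CC)(CC)CC)[C@@](C)(CC/C=C(\C)CC/C=C(\C)CO)[C@@H]1CCCO[Si](C)(C)C(C)(C)C | intermediate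
25 | ethyl (2Z)-2-[(2R,3S,4S)-3-[(3E,7E)-9-bromo-4,8-dimethylnona-3,7-dien-1-yl]-2-[3-(tert-butyldimethylsilyloxy)propyl]-3,4-dimethyl-4-(triethylsilyloxy)cyclohexylidene]propanoate | C/C(C(=O)OCC)=C1\CC[C@](C)(O[Si](CC)(CC)CC)[C@@](C)(CC/C=C(\C)CC/C=C(\C)CBr)[C@@H]1CCCO[Si](C)(C)C(C)(C)C | intermediate
26 | 3-methylbut-2-enal | CC(C)=CC=O | starting material
27 | propane-1,3-dithiol | SCCCS | starting material
28 | 2-(2-methylprop-1-en-1-yl)-1,3-dithiane | CC(C)=CC1SCCCS1 | intermediate
29 | 2-lithio-2-(2-methylprop-1-en-1-yl)-1,3-dithiane | [Li]C1(C=C(C)C)SCCCS1 | intermediate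
30 | ethyl (2Z)-2-[(2R,3S,4S)-2-[3-(tert-butyldimethylsilyloxy)propyl]-3-[(3E,7E)-4,8-dimethyl-9-[2-(2-methylprop-1-en-1-yl)-1,3-dithian-2-yl]nona-3,7-dien-1-yl]-3,4-dimethyl-4-(triethylsilyloxy)cyclohexylidene]propanoate | C/C(C(=O)OCC)=C1\CC[C@](C)(O[Si](CC)(CC)CC)[C@@](C)(CC/C=C(\C)CC/C=C(\C)CC2(C=C(C)C)SCCCS2)[C@@H]1CCCO[Si](C)(C)C(C)(C)C | intermediate
31 | ethyl (2Z)-2-[(2R,3S,4S)-2-[3-(tert-butyldimethylsilyloxy)propyl]-3,4-dimethyl-4-(triethylsilyloxy)-3-[(3E,7E)-4,8,12-trimethyl-10-oxotrideca-3,7,11-trien-1-yl]cyclohexylidene]propanoate | C/C(C(=O)OCC)=C1\CC[C@](C)(O[Si](CC)(CC)CC)[C@@](C)(CC/C=C(\C)CC/C=C(\C)CC(=O)C=C(C)C)[C@@H]1CCCO[Si](C)(C)C(C)(C)C | intermediate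
32 | ethyl (2Z)-2-[(2R,3S,4S)-2-[3-(tert-butyldimethylsilyloxy)propyl]-3-[(3E,7E,10S)-10-hydroxy-4,8,12-trimethyltrideca-3,7,11-trien-1-yl]-3,4-dimethyl-4-(triethylsilyloxy)cyclohexylidene]propanoate | C/C(C(=O)OCC)=C1\CC[C@](C)(O[Si](CC)(CC)CC)[C@@](C)(CC/C=C(\C)CC/C=C(\C)C[C@H](O)C=C(C)C)[C@@H]1CCCO[Si](C)(C)C(C)(C)C | intermediate
33 | (2Z)-2-[(2R,3S,4S)-2-[3-(tert-butyldimethylsilyloxy)propyl]-3-[(3E,7E,10S)-10-hydroxy-4,8,12-trimethyltrideca-3,7,11-trien-1-yl]-3,4-dimethyl-4-(triethylsilyloxy)cyclohexylidene]propan-1-ol | C/C(CO)=C1\CC[C@](C)(O[Si](CC)(CC)CC)[C@@](C)(CC/C=C(\C)CC/C=C(\C)C[C@H](O)C=C(C)C)[C@@H]1CCCO[Si](C)(C)C(C)(C)C | intermediate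
34 | (2Z)-2-[(2R,3S,4S)-2-[3-(tert-butyldimethylsilyloxy)propyl]-3-[(3E,7E,10S)-10-hydroxy-4,8,12-trimethyltrideca-3,7,11-trien-1-yl]-3,4-dimethyl-4-(triethylsilyloxy)cyclohexylidene]propanal | C/C(C=O)=C1\CC[C@](C)(O[Si](CC)(CC)CC)[C@@](C)(CC/C=C(\C)CC/C=C(\C)C[C@H](O)C=C(C)C)[C@@H]1CCCO[Si](C)(C)C(C)(C)C | intermediate
35 | (2Z)-2-[(2R,3S,4S)-4-hydroxy-3-[(3E,7E,10S)-10-hydroxy-4,8,12-trimethyltrideca-3,7,11-trien-1-yl]-2-(3-hydroxypropyl)-3,4-dimethylcyclohexylidene]propanal | C/C(C=O)=C1\CC[C@](C)(O)[C@@](C)(CC/C=C(\C)CC/C=C(\C)C[C@H](O)C=C(C)C)[C@@H]1CCCO | intermediate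
36 | (2Z)-2-[(2R,3S,4S)-3-[(3E,7E,10S)-10-[(2R)-3,3-dimethyloxiran-2-yl]-10-hydroxy-4,8-dimethyldeca-3,7-dien-1-yl]-4-hydroxy-2-(3-hydroxypropyl)-3,4-dimethylcyclohexylidene]propanal (CNP0161066.1) | C/C(C=O)=C1\CC[C@](C)(O)[C@@](C)(CC/C=C(\C)CC/C=C(\C)C[C@H](O)[C@H]2OC2(C)C)[C@@H]1CCCO | target

**Step count.** Total: 23 steps. Longest linear sequence: 22 steps (steps 1–15 and 17–23, from δ-valerolactone); step 16 is a one-step side branch.

**Steps most likely to fail**

1. Step 13 (ring closure). The processes at risk are incomplete hydroboration of the doubly neopentylic vinyl group and slow oxidative addition at the congested tetrasubstituted enol triflate, which would let base-induced S–O cleavage and protodeboronation overtake the coupling. Fallback, from 21: hydroboration as before, then oxidation (NaBO3·4H2O), gives the primary alcohol F1. This is converted (I2, PPh3, imidazole) into the primary iodide F2. Zinc insertion (Zn, LiCl, THF) gives the alkylzinc iodide F3. A base-free intramolecular Negishi coupling (Pd(OAc)2, 2-dicyclohexylphosphino-2′,6′-dimethoxybiphenyl, THF) then forms the same C-1–C-6 bond with retention of alkene geometry and returns to the route at 23.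

2. Step 12 (enol triflation). The process at risk is erosion of alkene geometry during O-sulfonylation, through partial chelation or equilibration of the enolate, which would carry the wrong isomer into the ring closure. Fallback, from 20: sulfonylation through an N-sulfonylammonium intermediate with amine bases only (TsCl, N-methylimidazole, Et3N, MeCN), a metal-free protocol for α-substituted β-keto esters, should give the (E)-enol tosylate F4. This is a stable compound from which a minor geometric isomer can be removed by chromatography or crystallisation. Hydroboration with 9-BBN gives the alkylborane F5, and coupling of this less reactive sulfonate (Pd(OAc)2, 2-dicyclohexylphosphino-2′,6′-dimethoxybiphenyl, Cs2CO3, THF/H2O) returns to the route at 23.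

3. Step 6 (vinyl addition). The process at risk is weak or reversed facial discrimination in the carbonyl addition, since only a methyl and a primary alkyl group distinguish the two faces once the largest branch is anti. Fallback, from 10, by exchanging the roles of nucleophile and ketone substituent: the methyl ketone is converted (Me3SiOTf, Et3N, CH2Cl2) into the trimethylsilyl enol ether F6, which is aminomethylated with dimethyl(methylidene)ammonium iodide to the Mannich base F7. Quaternisation and elimination (MeI; NaHCO3) give the vinyl ketone F8. 1,2-Addition of MeLi (THF, −78 °C) gives the lithium alkoxide F9, which lactonises on warming and returns to the route at 13. The same steric bias now places the methyl group where the vinyl group entered before, so a preference for the unwanted C-4 epimer in step 6 becomes a preference for the wanted one. With a weak bias in either sequence the lactone epimers are separated at 13.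

**Further compounds**

F1 | step 13 | ethyl (2E,4S,5S,8E)-4-[3-(tert-butyldimethylsilyloxy)propyl]-5-[(2S)-4-hydroxy-2-(triethylsilyloxy)butan-2-yl]-2,5,9,13-tetramethyl-3-(trifluoromethylsulfonyloxy)tetradeca-2,8,12-trienoate | C/C(C(=O)OCC)=C(\OS(=O)(=O)C(F)(F)F)[C@@H](CCCO[Si](C)(C)C(C)(C)C)[C@](C)(CC/C=C(\C)CCC=C(C)C)[C@@](C)(O[Si](CC)(CC)CC)CCO
F2 | step 13 | primary iodide corresponding to F1 (4-iodo-2-(triethylsilyloxy)butan-2-yl group) | C/C(C(=O)OCC)=C(\OS(=O)(=O)C(F)(F)F)[C@@H](CCCO[Si](C)(C)C(C)(C)C)[C@](C)(CC/C=C(\C)CCC=C(C)C)[C@@](C)(O[Si](CC)(CC)CC)CCI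
F3 | step 13 | alkylzinc iodide from F2 | C/C(C(=O)OCC)=C(\OS(=O)(=O)C(F)(F)F)[C@@H](CCCO[Si](C)(C)C(C)(C)C)[C@](C)(CC/C=C(\C)CCC=C(C)C)[C@@](C)(O[Si](CC)(CC)CC)CC[Zn]I
F4 | step 12 | ethyl (2E,4S,5S,8E)-4-[3-(tert-butyldimethylsilyloxy)propyl]-2,5,9,13-tetramethyl-3-(4-methylphenylsulfonyloxy)-5-[(2S)-2-(triethylsilyloxy)but-3-en-2-yl]tetradeca-2,8,12-trienoate | C/C(C(=O)OCC)=C(\OS(=O)(=O)c1ccc(C)cc1)[C@@H](CCCO[Si](C)(C)C(C)(C)C)[C@](C)(CC/C=C(\C)CCC=C(C)C)[C@@](C)(O[Si](CC)(CC)CC)C=C
F5 | step 12 | B-alkyl-9-borabicyclo[3.3.1]nonane from hydroboration of the vinyl group of F4 | C/C(C(=O)OCC)=C(\OS(=O)(=O)c1ccc(C)cc1)[C@@H](CCCO[Si](C)(C)C(C)(C)C)[C@](C)(CC/C=C(\C)CCC=C(C)C)[C@@](C)(O[Si](CC)(CC)CC)CCB1C2CCCC1CCC2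
F6 | step 6 | trimethylsilyl enol ether of methyl ketone 10 | COC(=O)[C@@H](CCCO[Si](C)(C)C(C)(C)C)[C@](C)(CC/C=C(\C)CCC=C(C)C)C(=C)O[Si](C)(C)C
F7 | step 6 | methyl (2S,3S,6E)-2-[3-(tert-butyldimethylsilyloxy)propyl]-3-[3-(dimethylamino)propanoyl]-3,7,11-trimethyldodeca-6,10-dienoate | COC(=O)[C@@H](CCCO[Si](C)(C)C(C)(C)C)[C@](C)(CC/C=C(\C)CCC=C(C)C)C(=O)CCN(C)C
F8 | step 6 | methyl (2S,3S,6E)-2-[3-(tert-butyldimethylsilyloxy)propyl]-3,7,11-trimethyl-3-(prop-2-enoyl)dodeca-6,10-dienoate | COC(=O)[C@@H](CCCO[Si](C)(C)C(C)(C)C)[C@](C)(CC/C=C(\C)CCC=C(C)C)C(=O)C=C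
F9 | step 6 | lithium alkoxide of the (S)-vinyl carbinol (lithium counterpart of 12) | COC(=O)[C@@H](CCCO[Si](C)(C)C(C)(C)C)[C@](C)(CC/C=C(\C)CCC=C(C)C)[C@@](C)(O[Li])C=C
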